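## Structural features

2-O-Acetylzeylenone is a single carbocycle, a cyclohex-4-en-6-one (C1–C6) with one exocyclic carbon, the C7 methylene on C1. C1 is a quaternary carbinol carbon with a free tertiary hydroxyl and the benzoyloxymethyl group; C2 carries the acetate, C3 an allylic benzoate, and C4=C5 is conjugated to the C6 ketone, which is bonded back to C1. The three stereocentres C1 (S), C2 (S) and C3 (R) are contiguous: the C1 and C2 oxygens are cis, and the C3 oxygen is trans to the C2 oxygen. Fragile elements are the γ-benzoyloxy enone (base can remove H3 and start elimination towards an arene), the tertiary α-hydroxy ketone, and four neighbouring oxygens over which acyl groups can migrate (O7 to O1, O3 to O2, O2 to O1). The real difficulty is twofold: fixing the quaternary C1 carbinol relative to C2 and C3, and ending with four different states on O1, O2, O3 and O7 (free, acetyl, benzoyl, benzoyl). The key step exploits the array C7–C1–C6–C5=C4 with C7 at the acid level, a γ,δ-unsaturated acid. Its [3,3] retron puts the acyl oxygen on C4, so C2–C3–C4 become three adjacent carbinol carbons, the C3–C4–C5 segment of D-gluconic acid in its 1,5-lactone. Sugar numbering is used for the lactones and target numbering for the carbocycles: target C7, C1, C2, C3, C4, C5, C6 correspond to sugar C1, C2, C3, C4, C5, C6, C7.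

## Logic of the disconnections

**28 ⇒ 27 ⇒ 26.** The C6 carbonyl is traced back to a C6–O single bond carrying an oxidatively removable benzyl-type ether. The enone is placed last because it would not survive hydride, fluoride or amide bases. The gain is that every earlier intermediate is a plain allylic ether. The demand is that ether cleavage spares two benzoates, an acetate, the alkene and the free tertiary hydroxyl, and that the final oxidation is neutral.

**26 ⇒ 24 ⇒ 20.** The O2–acetyl bond (from 25) and the O3–benzoyl bond (from 18) are cut. O1 is tertiary and needs no protection; O2 and O3 are told apart by the cis relation of O1 and O2, which is bridged temporarily with 21 (intermediates 22 and 23). The gain is triol 20, in which nothing has yet been differentiated. The demand is that the bridge forms only across the cis pair and that the O3 benzoate does not migrate once O2 is free again.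

**20 ⇒ 19 ⇒ 17 ⇒ 16.** Three O–Si bonds, the O7–benzoyl bond (from 18) and the oxidation level of C7 are taken back. O7 is benzoylated while O1–O3 are still silylated, which makes that acylation unambiguous. The gain is acid 16, which contains the rearrangement retron. The demand is that hydride reduces a hindered α-silyloxy acid without silyl migration and that fluoride does not move the benzoate.

**16 ⇒ 12.** The C1–C6 ring bond is cut, the C4–O bond is restored and the alkene moves from C4=C5 to C5=C6. The gain is large: the carbocycle becomes a sugar lactone, C2 and C3 become the existing trans sugar C3 and C4, and the quaternary centre becomes an enolisable CH. The demand is enolisation to 14 without loss of the β-silyloxy group, a boat-mode shift to 15, and faithful chirality transfer from the alkenyl-bearing carbinol carbon.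

**12 ⇒ 4 + 10.** The C5=C6 double bond is cut as a carbonyl olefination; the one-carbon unit and the future C6 oxygen come from 10 through 11. The gain is a return to a six-carbon sugar. The demand is that 11 adds to the aldehyde faster than it deprotonates it or attacks the lactone, and that the E isomer is obtained.

**10 ⇒ 7 + 8 ⇒ 5 + 6.** The P–C bond (8 with chloride 9, made from 7) and the O–CH2 bond (5 with 6) are cut, because 10 is not a catalogue reagent. The demand is that the hydrolytically labile 9 is used as formed.

**4 ⇒ 3 ⇒ 1 + 2.** The aldehyde is taken back to the primary silyl ether and four O–Si bonds to 1 and 2. Uniform silylation needs no selectivity, and only the primary silyl ether is oxidised directly. The demand is that the δ-lactone is preserved during silylation, that the secondary silyl ethers survive the oxidation, and that the formyl-bearing carbon is not epimerised.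

## Other disconnections considered

**Alternative 1:** The cut is the C3–C4 ring bond. In the forward step CrCl2 with catalytic NiCl2 would convert the (Z)-β-iodoenone aldehyde A1 into an alkenylchromium species (trivalent chromium) at C4 that adds to the C3 aldehyde and gives the hydroxy enone acetonide A2.
- In favour: the ring, the C4=C5 alkene and the C6 ketone arrive together at the final oxidation level. The reagent is aldehyde-selective and neutral. The acetonide already separates O1/O2 from O3, so A2 would be three operations from the target (benzoylation, acetal hydrolysis, acetylation).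
- Against: C3 is created in the closure by substrate induction, and the trans O2/O3 relation is not guaranteed. A1 requires a separate enantioselective construction of the quaternary C1 centre, an epimerisable α-alkoxy aldehyde, and an iodoenone whose Z geometry is mandatory. Chromium is used in stoichiometric amount.
- Comparison: on structure the chosen plan is stronger, since C2 and C3 come from the sugar and C1 by transfer. On mechanism the two are equal as intramolecular six-ring closures, and the alternative is better in avoiding an enolate with a β-leaving group. On step economy the alternative is better after its key step (three steps against seven) and probably worse before it.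

**Alternative 2:** The cut is the C1–C2 bond between the two carbinol carbons. SmI2 would reduce the aldehyde and ketone of the (Z)-alkene-linked keto-aldehyde A3 to ketyls that couple to the cis-diol A4.
- In favour: the cis tertiary–secondary diol forms in one step, and samarium-bridged coupling normally gives cis diols with the new hydroxyl anti to a neighbouring alkoxy group. It is therefore the equal of the chosen plan for the C1/C2 relation and better in needing no basic enolate. O3 and O7 carry the same ether, so both benzoates could be introduced together, a cleaner differentiation than in the chosen plan.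
- Against: two stereocentres rest on induction. In A3 the aldehyde α-carbon is allylic and oxygenated (epimerisation, alkene migration), and the ketone has two α-oxygens that divalent samarium can cleave reductively. The C6 stereocentre must be made enantioselectively only to be oxidised later.
- Comparison: structure favours the chosen plan (commercial chiral source, transfer); mechanism is about equal in risk; step count after the key step is about equal and before it probably longer.

**Alternative 3:** The cuts are the C3–O and C6–O bonds. Photosensitised singlet oxygen would add to the diene acetonide A5 on the face opposite the acetal and give the endoperoxide A6; base-induced opening with loss of H6 would then lead to A2.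
- In favour: both missing oxygens arrive in one step with the correct C2/C3 trans relation, the reagent is oxygen and light, and the endgame from A2 is three steps. This is clearly better than the chosen plan in step and atom economy, and the cycloaddition is more predictable than an untested boat rearrangement.
- Against: A5, with a quaternary carbinol carbon of the right absolute configuration, is not a catalogue compound and would need microbial ipso,ortho-dihydroxylation of a benzoate or a multistep synthesis. The opening of A6 must remove the more hindered H6 and not H3. Such dienes also dimerise and aromatise easily.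
- Comparison: equal in relative stereocontrol; the chosen plan is better in the source of absolute configuration and commercial starting materials; the alternative is better in length. Its regioselective peroxide opening is a risk of the same order as the selective acylation in the chosen plan.

Key step: step 6

Remark on the chemistry: the drawn E enol ether and the (6S) acid are mutually consistent with a boat rearrangement, so no structure needed correcting; the Z isomer would give the (6R) epimer, which ends as the same ketone. The six-membered lactone gives a six-membered carbocycle, so the step removes the ring oxygen without changing ring size.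

## Route

Step 1
Reactants: 1 D-glucono-1,5-lactone; 2 chlorotriethylsilane
Product: 3 2,3,4,6-tetrakis-O-(triethylsilyl)-D-glucono-1,5-lactone
Conditions: Et3SiCl, N-methylmorpholine, DMAP (cat.), THF/DMF, 0 °C → rt
Reagents that add atoms: chlorotriethylsilane (2), CC[Si](Cl)(CC)CC
Why: Exhaustive O-silylation with a silyl chloride and a weakly nucleophilic amine, which should keep the δ-lactone from opening or isomerising; no stereocentre is touched.

Step 2
Reactants: 3 2,3,4,6-tetrakis-O-(triethylsilyl)-D-glucono-1,5-lactone
Product: 4 (2S,3R,4S,5R)-6-oxo-3,4,5-tris(triethylsilyloxy)oxane-2-carbaldehyde (sugar C6 aldehyde of the tris-silylated D-glucono-1,5-lactone)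
Conditions: (COCl)2, DMSO, CH2Cl2, −78 → −35 °C; then Et3N, −78 → 0 °C
Reagents that add atoms: none
Why: Swern oxidation applied directly to a primary triethylsilyl ether: the unhindered silyl ether oxygen attacks the chlorosulfonium salt and loses silicon, the hindered secondary silyl ethers do not, and amine-induced collapse of the alkoxysulfonium gives the aldehyde; the formyl-bearing carbon must keep its configuration, so the amine is added cold and the aldehyde used at once.

Step 3
Reactants: 5 4-methoxybenzyl alcohol; 6 chloromethyl methyl sulfide
Product: 7 4-methoxybenzyl methylthiomethyl ether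
Conditions: NaH, NaI (cat.), DME, 0 °C → rt
Reagents that add atoms: chloromethyl methyl sulfide (6), CSCCl
Why: Williamson ether synthesis; the alkoxide displaces chloride (iodide catalysis) at the sulfur-activated methylene.

Step 4
Reactants: 7 4-methoxybenzyl methylthiomethyl ether; 8 triphenylphosphine
Product: 10 {[(4-methoxybenzyl)oxy]methyl}triphenylphosphonium chloride, via chloromethyl ether 9 (not isolated)
Conditions: SO2Cl2, CH2Cl2, −78 °C, then evaporate; PPh3, PhMe, rt
Reagents that add atoms: sulfuryl chloride, O=S(=O)(Cl)Cl; triphenylphosphine (8), c1ccc(cc1)P(c1ccccc1)c1ccccc1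
Why: Chlorinolysis of the O,S-acetal to the α-chloro ether 9, followed by SN2 quaternisation of the phosphine; volatile sulfur by-products are removed before the phosphine is added.

Step 5
Reactants: 4 (2S,3R,4S,5R)-6-oxo-3,4,5-tris(triethylsilyloxy)oxane-2-carbaldehyde; 10 {[(4-methoxybenzyl)oxy]methyl}triphenylphosphonium chloride
Product: 12 (3R,4S,5R,6R)-6-{(E)-2-[(4-methoxybenzyl)oxy]ethenyl}-3,4,5-tris(triethylsilyloxy)oxan-2-one (D-gluco configuration), via phosphorus ylide 11 (not isolated)
Conditions: 10, KN(SiMe3)2 (slightly less than 10), THF, −78 → 0 °C; then 4, −78 → 0 °C; Et3N-deactivated silica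
Reagents that add atoms: phosphonium salt 10 (as ylide 11), COc1ccc(COC[P+](c2ccccc2)(c2ccccc2)c2ccccc2)cc1.[Cl-]
Why: Wittig olefination with an alkoxymethylene ylide, which adds to the aldehyde far faster than to the lactone at low temperature; a slight deficit of base avoids free amide, and the E isomer 12 is separated by chromatography (the Z isomer is equally usable, as noted in the remark).

Step 6
Reactants: 12 (3R,4S,5R,6R)-6-{(E)-2-[(4-methoxybenzyl)oxy]ethenyl}-3,4,5-tris(triethylsilyloxy)oxan-2-one; 13 chlorotrimethylsilane
Product: 16 (1R,2S,3R,6S)-6-[(4-methoxybenzyl)oxy]-1,2,3-tris(triethylsilyloxy)cyclohex-4-ene-1-carboxylic acid, via silyl ketene acetal 14 (not isolated), via trimethylsilyl ester 15 (not isolated)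
Conditions: Me3SiCl/Et3N, THF, −95 °C; LiN(iPr)2 added slowly; → rt, then PhMe, 70 °C; aq. citric acid/THF
Reagents that add atoms: chlorotrimethylsilane (13), C[Si](C)(C)Cl (its silyl group is present in 14 and 15 and is lost on hydrolysis to 16)
Why: Ireland–Claisen rearrangement: deprotonation at the lactone α-carbon (sugar C2) with the silyl chloride already present traps the enolate as the endocyclic silyl ketene acetal 14, and on warming a concerted suprafacial [3,3] shift forms C1–C6, breaks the lactone C4–O bond and leaves C4=C5 and the silyl ester 15, which dilute acid hydrolyses to 16. The closest known reaction type is the ester-enolate Claisen rearrangement of alkenyl lactone silyl ketene acetals to cycloalkenecarboxylic acids, and that of glycal esters, which share the γ-alkoxyallyl ester motif. The cyclohexene closes because the two alkene carbons bridge positions 3 and 6 of the oxane; the tether forbids a chair, so the array passes through a boat resembling bicyclo[2.2.2]octane. C1 is controlled by the alkenyl-bearing carbinol carbon (sugar C5): the alkenyl group can only reach the face of the planar ketene acetal carbon on which it stands, which puts C1–O cis to C2–O and the carboxyl cis to C3–O. C6 is controlled by the E geometry in the boat (C6–O trans to C1–O) and is erased later by oxidation. The selectivity needed is O-silylation over E1cB loss of the sugar C3 silyloxy group, secured by the in situ quench at low temperature and by the poor leaving ability of a silyloxy group. The two bulky trans-vicinal silyloxy groups at sugar C3 and C4 are expected to favour the axial-rich conformer that also holds the alkenyl group axial, and the alkoxy donor on the alkene terminus should ease C–O cleavage so that mild heating suffices.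

Step 7
Reactants: 16 (1R,2S,3R,6S)-6-[(4-methoxybenzyl)oxy]-1,2,3-tris(triethylsilyloxy)cyclohex-4-ene-1-carboxylic acid
Product: 17 {(1R,2S,3R,6S)-6-[(4-methoxybenzyl)oxy]-1,2,3-tris(triethylsilyloxy)cyclohex-4-en-1-yl}methanol
Conditions: LiAlH4, THF, 0 °C → rt
Reagents that add atoms: none
Why: Hydride reduction of a carboxylic acid to the primary alcohol; silyl ethers, the benzyl-type ether and the isolated alkene are inert, and the aluminium alkoxide formed is a poor partner for silyl migration.

Step 8
Reactants: 17 {(1R,2S,3R,6S)-6-[(4-methoxybenzyl)oxy]-1,2,3-tris(triethylsilyloxy)cyclohex-4-en-1-yl}methanol; 18 benzoyl chloride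
Product: 19 {(1R,2S,3R,6S)-6-[(4-methoxybenzyl)oxy]-1,2,3-tris(triethylsilyloxy)cyclohex-4-en-1-yl}methyl benzoate
Conditions: BzCl, pyridine, DMAP (cat.), CH2Cl2, 0 °C → rt
Reagents that add atoms: benzoyl chloride (18), O=C(Cl)c1ccccc1
Why: Acylation of the only free hydroxyl (primary O7) under nucleophilic catalysis; no selectivity is needed.

Step 9
Reactants: 19 {(1R,2S,3R,6S)-6-[(4-methoxybenzyl)oxy]-1,2,3-tris(triethylsilyloxy)cyclohex-4-en-1-yl}methyl benzoate
Product: 20 {(1S,2S,3R,6S)-1,2,3-trihydroxy-6-[(4-methoxybenzyl)oxy]cyclohex-4-en-1-yl}methyl benzoate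
Conditions: HF·pyridine, pyridine/THF, 0 °C → rt
Reagents that add atoms: none
Why: Fluoride-mediated cleavage of all three silyl ethers in a buffered, weakly acidic medium that leaves the benzoate in place and the benzyl-type ether intact.

Step 10
Reactants: 20 {(1S,2S,3R,6S)-1,2,3-trihydroxy-6-[(4-methoxybenzyl)oxy]cyclohex-4-en-1-yl}methyl benzoate; 21 phenylboronic acid; 18 benzoyl chloride
Product: 24 {(1S,2S,3R,6S)-3-(benzoyloxy)-1,2-dihydroxy-6-[(4-methoxybenzyl)oxy]cyclohex-4-en-1-yl}methyl benzoate, via phenylboronate 22 (not isolated), via benzoylated phenylboronate 23 (not isolated)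
Conditions: PhB(OH)2, PhMe, reflux (−H2O); then BzCl, pyridine, 0 °C → rt; then pinacol, rt
Reagents that add atoms: phenylboronic acid (21), OB(O)c1ccccc1 (present in 22 and 23 only); benzoyl chloride (18), O=C(Cl)c1ccccc1
Why: Transient boronate masking and acylation: the boronic acid condenses only with the cis O1/O2 pair to the cis-fused five-membered boronate 22 (the trans O2/O3 pair cannot be bridged), O3 is then the only free hydroxyl for pyridine-mediated benzoylation to 23, and transesterification with pinacol releases diol 24; no stereocentre is formed.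

Step 11
Reactants: 24 {(1S,2S,3R,6S)-3-(benzoyloxy)-1,2-dihydroxy-6-[(4-methoxybenzyl)oxy]cyclohex-4-en-1-yl}methyl benzoate; 25 acetic anhydride
Product: 26 {(1R,2S,3R,6S)-2-acetoxy-3-(benzoyloxy)-1-hydroxy-6-[(4-methoxybenzyl)oxy]cyclohex-4-en-1-yl}methyl benzoate
Conditions: Ac2O, pyridine, DMAP (cat.), CH2Cl2, 0 °C
Reagents that add atoms: acetic anhydride (25), CC(=O)OC(C)=O
Why: Esterification with an anhydride under nucleophilic catalysis; the secondary O2–H reacts while the tertiary O1–H is too hindered at 0 °C, and no stereocentre is touched (the C1 descriptor changes only because the priorities of its neighbours change).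

Step 12
Reactants: 26 {(1R,2S,3R,6S)-2-acetoxy-3-(benzoyloxy)-1-hydroxy-6-[(4-methoxybenzyl)oxy]cyclohex-4-en-1-yl}methyl benzoate
Product: 27 {(1R,2S,3R,6S)-2-acetoxy-3-(benzoyloxy)-1,6-dihydroxycyclohex-4-en-1-yl}methyl benzoate
Conditions: DDQ, CH2Cl2/pH 7 buffer, 0 °C → rt
Reagents that add atoms: none
Why: Oxidative cleavage of a 4-methoxybenzyl ether by DDQ (electron transfer, benzylic cation, capture by water, hemiacetal collapse); the esters, the alkene and the tertiary alcohol are inert, and water is kept present so that the cation is taken by water and not by O1.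

Step 13
Reactants: 27 {(1R,2S,3R,6S)-2-acetoxy-3-(benzoyloxy)-1,6-dihydroxycyclohex-4-en-1-yl}methyl benzoate
Product: 28 {(1S,2S,3R)-2-acetoxy-3-(benzoyloxy)-1-hydroxy-6-oxocyclohex-4-en-1-yl}methyl benzoate (2-O-acetylzeylenone)
Conditions: Dess–Martin periodinane, NaHCO3, CH2Cl2, rt
Reagents that add atoms: none
Why: Dess–Martin oxidation of the allylic secondary alcohol to the enone under buffered, base-free conditions that spare the γ-benzoyloxy enone and the tertiary alcohol; the C6 stereocentre is erased and C1–C3 are untouched.

## Compound list

1 | D-glucono-1,5-lactone | O=C1O[C@H](CO)[C@@H](O)[C@H](O)[C@H]1O | starting material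
2 | chlorotriethylsilane | CC[Si](Cl)(CC)CC | starting material
3 | 2,3,4,6-tetrakis-O-(triethylsilyl)-D-glucono-1,5-lactone | O=C1O[C@H](CO[Si](CC)(CC)CC)[C@@H](O[Si](CC)(CC)CC)[C@H](O[Si](CC)(CC)CC)[C@H]1O[Si](CC)(CC)CC | intermediate
4 | (2S,3R,4S,5R)-6-oxo-3,4,5-tris(triethylsilyloxy)oxane-2-carbaldehyde | O=C1O[C@H](C=O)[C@@H](O[Si](CC)(CC)CC)[C@H](O[Si](CC)(CC)CC)[C@H]1O[Si](CC)(CC)CC | intermediate
5 | 4-methoxybenzyl alcohol | COc1ccc(CO)cc1 | starting material
6 | chloromethyl methyl sulfide | CSCCl | starting material
7 | 4-methoxybenzyl methylthiomethyl ether | COc1ccc(COCSC)cc1 | intermediate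
8 | triphenylphosphine | c1ccc(cc1)P(c1ccccc1)c1ccccc1 | starting material
9 | 4-methoxybenzyl chloromethyl ether | COc1ccc(COCCl)cc1 | intermediate
10 | {[(4-methoxybenzyl)oxy]methyl}triphenylphosphonium chloride | COc1ccc(COC[P+](c2ccccc2)(c2ccccc2)c2ccccc2)cc1.[Cl-] | intermediate
11 | {[(4-methoxybenzyl)oxy]methylidene}triphenylphosphorane | COc1ccc(COC=P(c2ccccc2)(c2ccccc2)c2ccccc2)cc1 | intermediate
12 | (3R,4S,5R,6R)-6-{(E)-2-[(4-methoxybenzyl)oxy]ethenyl}-3,4,5-tris(triethylsilyloxy)oxan-2-one | O=C1O[C@H](/C=C/OCc2ccc(OC)cc2)[C@@H](O[Si](CC)(CC)CC)[C@H](O[Si](CC)(CC)CC)[C@H]1O[Si](CC)(CC)CC | intermediate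
13 | chlorotrimethylsilane | C[Si](C)(C)Cl | starting material
14 | 6-{(E)-2-[(4-methoxybenzyl)oxy]ethenyl}-3,4,5-tris(triethylsilyloxy)-2-(trimethylsilyloxy)-5,6-dihydro-4H-pyran, C4, C5 and C6 configured as in 12 | C[Si](C)(C)OC1=C(O[Si](CC)(CC)CC)[C@@H](O[Si](CC)(CC)CC)[C@H](O[Si](CC)(CC)CC)[C@@H](/C=C/OCc2ccc(OC)cc2)O1 | intermediate
15 | trimethylsilyl (1R,2S,3R,6S)-6-[(4-methoxybenzyl)oxy]-1,2,3-tris(triethylsilyloxy)cyclohex-4-ene-1-carboxylate | CC[Si](CC)(CC)O[C@H]1[C@H](O[Si](CC)(CC)CC)C=C[C@H](OCc2ccc(OC)cc2)[C@]1(O[Si](CC)(CC)CC)C(=O)O[Si](C)(C)C | intermediate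
16 | (1R,2S,3R,6S)-6-[(4-methoxybenzyl)oxy]-1,2,3-tris(triethylsilyloxy)cyclohex-4-ene-1-carboxylic acid | CC[Si](CC)(CC)O[C@H]1[C@H](O[Si](CC)(CC)CC)C=C[C@H](OCc2ccc(OC)cc2)[C@]1(O[Si](CC)(CC)CC)C(=O)O | intermediate
17 | {(1R,2S,3R,6S)-6-[(4-methoxybenzyl)oxy]-1,2,3-tris(triethylsilyloxy)cyclohex-4-en-1-yl}methanol | CC[Si](CC)(CC)O[C@H]1[C@H](O[Si](CC)(CC)CC)C=C[C@H](OCc2ccc(OC)cc2)[C@]1(O[Si](CC)(CC)CC)CO | intermediate
18 | benzoyl chloride | O=C(Cl)c1ccccc1 | starting material
19 | {(1R,2S,3R,6S)-6-[(4-methoxybenzyl)oxy]-1,2,3-tris(triethylsilyloxy)cyclohex-4-en-1-yl}methyl benzoate | CC[Si](CC)(CC)O[C@H]1[C@H](O[Si](CC)(CC)CC)C=C[C@H](OCc2ccc(OC)cc2)[C@]1(O[Si](CC)(CC)CC)COC(=O)c1ccccc1 | intermediate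
20 | {(1S,2S,3R,6S)-1,2,3-trihydroxy-6-[(4-methoxybenzyl)oxy]cyclohex-4-en-1-yl}methyl benzoate | O[C@H]1[C@H](O)C=C[C@H](OCc2ccc(OC)cc2)[C@]1(O)COC(=O)c1ccccc1 | intermediate
21 | phenylboronic acid | OB(O)c1ccccc1 | starting material
22 | cyclic phenylboronate of 20 across O1 and O2 (O3–H free) | c1ccccc1B1O[C@H]2[C@H](O)C=C[C@H](OCc3ccc(OC)cc3)[C@]2(O1)COC(=O)c1ccccc1 | intermediate
23 | O3-benzoate of boronate 22 | c1ccccc1B1O[C@H]2[C@H](OC(=O)c3ccccc3)C=C[C@H](OCc3ccc(OC)cc3)[C@]2(O1)COC(=O)c1ccccc1 | intermediate
24 | {(1S,2S,3R,6S)-3-(benzoyloxy)-1,2-dihydroxy-6-[(4-methoxybenzyl)oxy]cyclohex-4-en-1-yl}methyl benzoate | O[C@H]1[C@H](OC(=O)c2ccccc2)C=C[C@H](OCc2ccc(OC)cc2)[C@]1(O)COC(=O)c1ccccc1 | intermediate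
25 | acetic anhydride | CC(=O)OC(C)=O | starting material
26 | {(1R,2S,3R,6S)-2-acetoxy-3-(benzoyloxy)-1-hydroxy-6-[(4-methoxybenzyl)oxy]cyclohex-4-en-1-yl}methyl benzoate | CC(=O)O[C@H]1[C@H](OC(=O)c2ccccc2)C=C[C@H](OCc2ccc(OC)cc2)[C@]1(O)COC(=O)c1ccccc1 | intermediate
27 | {(1R,2S,3R,6S)-2-acetoxy-3-(benzoyloxy)-1,6-dihydroxycyclohex-4-en-1-yl}methyl benzoate | CC(=O)O[C@H]1[C@H](OC(=O)c2ccccc2)C=C[C@H](O)[C@]1(O)COC(=O)c1ccccc1 | intermediate
28 | {(1S,2S,3R)-2-acetoxy-3-(benzoyloxy)-1-hydroxy-6-oxocyclohex-4-en-1-yl}methyl benzoate (2-O-acetylzeylenone) | CC(=O)O[C@H]1[C@H](OC(=O)c2ccccc2)C=CC(=O)[C@]1(O)COC(=O)c1ccccc1 | target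

## Step count and least certain steps

Total step count: 13. Longest linear sequence: 11 steps (steps 1, 2 and 5–13 from 1; equally steps 3, 4 and 5–13 from 5).

**Step 6 (key step).** Most likely failure: expulsion of the sugar C3 silyloxy group from the lithium enolate before silylation, because the conformer that reaches the boat also aligns that C–O bond with the enolate. A second possibility is that the crowded boat is not reached and the ketene acetal is lost by hydrolysis or ionisation of the γ-alkoxyallyl ester. Fallback, from 12 and returning at 17: soft enolisation with iPr3SiOTf and Et3N in toluene forms the triisopropylsilyl ketene acetal F1 without a free enolate. Heating should rearrange it to the triisopropylsilyl ester F2, which LiAlH4 reduces directly to 17.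

**Step 5.** Most likely failure: the basic ylide deprotonates the formyl-bearing carbon (epimerisation, which would invert the later chirality transfer, or β-elimination of the neighbouring silyloxy group), adds to the lactone carbonyl, or gives poor E/Z control. Fallback, from 4 and returning at 12: a chromium-mediated olefination under neutral conditions (CrCl2, Cl2CHBpin, LiI, THF) should give the (E)-alkenylboronate F3. A stereoretentive copper-mediated C–O coupling with 5 (Cu(OAc)2, Et3N, CH2Cl2, air, limited excess of 5 to curb lactone alcoholysis) then gives 12 as the E isomer.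

**Step 2.** Most likely failure: loss of secondary silyl groups during the acidic activation phase, or amine-induced epimerisation or β-elimination of the α-acyloxy aldehyde. Fallback, from 3 and returning at 4: selective removal of the primary silyl group with buffered HF·pyridine at low temperature gives the primary alcohol F4, which is oxidised with Dess–Martin periodinane/NaHCO3 in the absence of amine base.

**Step 10.** Most likely failure: incomplete masking of the cis-diol, so that O2 is also benzoylated, or benzoyl migration from O3 to O2 after the boronate is removed. Fallback, from 20 and returning at 24: 2,2-dimethoxypropane with pyridinium tosylate gives the isolable O1,O2-isopropylidene acetal F5. Benzoylation gives its O3-benzoate F6, and aqueous acetic acid at 40 °C removes the acetal.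

**Step 7.** Most likely failure: migration of the tertiary silyl group to the new primary alkoxide, or stalling at the hindered carboxylate. Fallback, from 16 and returning at 17: Me3SiCHN2 in MeOH/PhMe gives the methyl ester F7, which iBu2AlH in CH2Cl2 at −78 °C reduces to 17 through aluminium alkoxides only.

## Further compounds

F1 | step 6 | triisopropylsilyl ketene acetal of 12 | CC(C)[Si](C(C)C)(C(C)C)OC1=C(O[Si](CC)(CC)CC)[C@@H](O[Si](CC)(CC)CC)[C@H](O[Si](CC)(CC)CC)[C@@H](/C=C/OCc2ccc(OC)cc2)O1
F2 | step 6 | triisopropylsilyl (1R,2S,3R,6S)-6-[(4-methoxybenzyl)oxy]-1,2,3-tris(triethylsilyloxy)cyclohex-4-ene-1-carboxylate | CC[Si](CC)(CC)O[C@H]1[C@H](O[Si](CC)(CC)CC)C=C[C@H](OCc2ccc(OC)cc2)[C@]1(O[Si](CC)(CC)CC)C(=O)O[Si](C(C)C)(C(C)C)C(C)C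
F3 | step 5 | (E)-alkenylboronate: 6-[(E)-2-(4,4,5,5-tetramethyl-1,3,2-dioxaborolan-2-yl)ethenyl]-3,4,5-tris(triethylsilyloxy)oxan-2-one, D-gluco | O=C1O[C@H](/C=C/B2OC(C)(C)C(C)(C)O2)[C@@H](O[Si](CC)(CC)CC)[C@H](O[Si](CC)(CC)CC)[C@H]1O[Si](CC)(CC)CC
F4 | step 2 | 2,3,4-tris-O-(triethylsilyl)-D-glucono-1,5-lactone | O=C1O[C@H](CO)[C@@H](O[Si](CC)(CC)CC)[C@H](O[Si](CC)(CC)CC)[C@H]1O[Si](CC)(CC)CC
F5 | step 10 | O1,O2-isopropylidene acetal of 20 | CC1(C)O[C@H]2[C@H](O)C=C[C@H](OCc3ccc(OC)cc3)[C@@]2(COC(=O)c2ccccc2)O1
F6 | step 10 | O3-benzoate of acetal F5 | CC1(C)O[C@H]2[C@H](OC(=O)c3ccccc3)C=C[C@H](OCc3ccc(OC)cc3)[C@@]2(COC(=O)c2ccccc2)O1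
F7 | step 7 | methyl (1R,2S,3R,6S)-6-[(4-methoxybenzyl)oxy]-1,2,3-tris(triethylsilyloxy)cyclohex-4-ene-1-carboxylate | CC[Si](CC)(CC)O[C@H]1[C@H](O[Si](CC)(CC)CC)C=C[C@H](OCc2ccc(OC)cc2)[C@]1(O[Si](CC)(CC)CC)C(=O)OC
A1 | alternative 1 | (Z)-β-iodoenone aldehyde on a 2,2-dimethyl-1,3-dioxolane (C3 aldehyde, C1 benzoyloxymethyl) | CC1(C)O[C@@H](C=O)[C@@](COC(=O)c2ccccc2)(C(=O)/C=C\I)O1
A2 | alternative 1 | C1,C2-O-isopropylidene 3-hydroxy enone with the C7 benzoate | CC1(C)O[C@H]2[C@H](O)C=CC(=O)[C@@]2(COC(=O)c2ccccc2)O1
A3 | alternative 2 | (Z)-alkene-linked keto-aldehyde (C2 aldehyde, C1 ketone) | O=C[C@H](OCc1ccc(OC)cc1)/C=C\[C@H](O[Si](C)(C)C(C)(C)C)C(=O)COCc1ccc(OC)cc1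
A4 | alternative 2 | 6-(tert-butyldimethylsilyloxy)-3-(4-methoxybenzyloxy)-1-(4-methoxybenzyloxymethyl)cyclohex-4-ene-cis-1,2-diol | O[C@H]1[C@H](OCc2ccc(OC)cc2)C=C[C@H](O[Si](C)(C)C(C)(C)C)[C@]1(O)COCc1ccc(OC)cc1
A5 | alternative 3 | acetonide of the 1-(benzoyloxymethyl)cyclohexa-3,5-diene-cis-1,2-diol | CC1(C)O[C@H]2C=CC=C[C@@]2(COC(=O)c2ccccc2)O1
A6 | alternative 3 | C3,C6-endoperoxide of diene A5 | CC1(C)O[C@H]2[C@@H]3OO[C@@H](C=C3)[C@@]2(COC(=O)c2ccccc2)O1
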